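## Retrosynthetic overview

1. Target 12 ⇐ bromohydrin 11 (C3–Cl by bromonium-assisted substitution of the tertiary alcohol) ⇐ α-bromo ketone 10 (C15 methyl by Grignard addition) ⇐ spiro enone 8 (C2–Br through a regiodefined enol ether).
2. Ring B, formed second: 8 ⇐ enal 4 + methyl vinyl ketone 5 by a photodienolate Michael addition (C6–C5 bond, quaternary spiro carbon, exocyclic C7=C14), then aldol condensation (C1=C2).
3. Ring A, formed first: 4 ⇐ bromo aldehyde 3 ⇐ citronellal enol acetate 2 by bromonium-initiated cyclization (C6–C11 bond, C10–Br).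
4. All chirality comes from (R)-citronellal 1: its methyl stereocenter (C7) steers C10 and is then erased; C10 controls C6, C6 controls C2, C2 controls C3.

Assumption: chamigrene numbering is used in the explanations (ring B = C1–C6 with C6 the spiro carbon, ring A = C6–C11, C14 = exocyclic methylene carbon, C15 = methyl on C3); commercial (R)-(+)-citronellal of high ee is the only source of chirality. The route is a proposal and has not been run.

## Route

Step 1
Reactants: 1 (R)-(+)-citronellal
Product: 2 (3R)-3,7-dimethylocta-1,6-dien-1-yl acetate (E/Z mixture)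
Conditions: Ac2O, Et3N, DMAP (10 mol%), 90 °C
Reagents that add atoms: acetic anhydride CC(=O)OC(C)=O
Why: Base-mediated O-acetylation of the aldehyde enolate (enol ester formation) masks the aldehyde as a weakly nucleophilic enol acetate; the C7 stereocenter is β to the carbonyl and is not touched, and the enol geometry is irrelevant later.

Step 2
Reactants: 2 (3R)-3,7-dimethylocta-1,6-dien-1-yl acetate
Product: 3 (1S,3R,6R)-3-bromo-2,2,6-trimethylcyclohexane-1-carbaldehyde
Conditions: NBS (1.05 equiv), HFIP, −10 °C; aq. NaHCO3 work-up
Reagents that add atoms: N-bromosuccinimide O=C1CCC(=O)N1Br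
Why: Bromonium-initiated cation–olefin (halo-polyene) cyclization terminated by the enol acetate closes ring A through a chair in which anti addition forces C10–Br equatorial and the C7 methyl stays equatorial (an axial methyl would be syn-diaxial to a C11 methyl), so C10 is set R, trans to the C7 methyl; the C6 epimer ratio does not matter because C6 is planarised in step 3.

Step 3
Reactants: 3 (1S,3R,6R)-3-bromo-2,2,6-trimethylcyclohexane-1-carbaldehyde
Product: 4 (5R)-5-bromo-2,6,6-trimethylcyclohex-1-ene-1-carbaldehyde
Conditions: IBX (2.5 equiv), DMSO, 75 °C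
Reagents that add atoms: none
Why: IBX α,β-dehydrogenation of the aldehyde through its enol can only use the C7–H (C11 is quaternary), giving the conjugated tetrasubstituted enal; the relay stereocenter C7 is erased and C10 is untouched.

Step 4
Reactants: 4 (5R)-5-bromo-2,6,6-trimethylcyclohex-1-ene-1-carbaldehyde; 5 methyl vinyl ketone
Product: 8 (6S,8R)-8-bromo-7,7-dimethyl-11-methylidenespiro[5.5]undec-1-en-3-one, via photodienol 6 (not isolated), via keto aldehyde 7 (not isolated)
Conditions: hν (365 nm LED), 5 (1.5 equiv), DBU (10 mol%), BHT (1 mol%), MeCN, 0 °C; then KOH, MeOH, 0 °C to rt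
Reagents that add atoms: none
Why: Proposed new method: n→π* excitation of the enal causes 1,5-hydrogen transfer from the cis γ-methyl (C14) to the carbonyl oxygen (photoenolization), giving the exocyclic dienol 6, which DBU deprotonates to a dienolate that is trapped at its α-carbon C6 by 5 in a Michael addition before it can reketonize, and the adduct 7 closes ring B by aldol condensation; 5 approaches C6 anti to the axial C11 methyl of the chair that keeps C10–Br equatorial, so the new C6–C5 bond is trans to bromine and the spiro center is set, and light is needed because thermal γ-deprotonation would give the endocyclic dienolate instead; the closest known reactions are the photodeconjugation of enals and enoates through photodienols with base-catalysed α-protonation, the trapping of photoenols from ortho-alkyl aryl ketones, and Robinson-type spiroannulation of α-branched aldehydes.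

Step 5
Reactants: 8 (6S,8R)-8-bromo-7,7-dimethyl-11-methylidenespiro[5.5]undec-1-en-3-one
Product: 10 (2S,6S,8R)-2,8-dibromo-7,7-dimethyl-11-methylidenespiro[5.5]undecan-3-one, via silyl enol ether 9 (not isolated)
Conditions: Et3SiH (1.2 equiv), RhCl(PPh3)3 (1 mol%), THF, 50 °C; then NBS, 0 °C; then LiBr (0.1 equiv), rt
Reagents that add atoms: N-bromosuccinimide O=C1CCC(=O)N1Br
Why: Catalytic 1,4-hydrosilylation of the enone gives only the C2=C3 silyl enol ether, so α-bromination occurs at C2 and not C4; bromine enters trans to the axial C7 branch on C6 (1,3-diaxial avoidance, as in the 2α-bromination of 3-keto steroids), and this equatorial bromide, cis to C11, is also the thermodynamic epimer reached by bromide exchange.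

Step 6
Reactants: 10 (2S,6S,8R)-2,8-dibromo-7,7-dimethyl-11-methylidenespiro[5.5]undecan-3-one
Product: 11 (2S,3R,6S,8R)-2,8-dibromo-3,7,7-trimethyl-11-methylidenespiro[5.5]undecan-3-ol
Conditions: MeMgBr (1.2 equiv), CH2Cl2–Et2O, −78 °C; aq. NH4Cl quench at −78 °C
Reagents that add atoms: methylmagnesium bromide C[Mg]Br
Why: Grignard 1,2-addition to the α-bromo ketone at low temperature gives the bromohydrin without epoxide closure (O and Br cannot become anti-periplanar in the preferred chair); the C3 configuration (equatorial attack drawn) is immaterial because step 7 is stereoconvergent.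

Step 7
Reactants: 11 (2S,3R,6S,8R)-2,8-dibromo-3,7,7-trimethyl-11-methylidenespiro[5.5]undecan-3-ol
Product: 12 (2R,6S,8S,9S)-2,8-dibromo-9-chloro-1,1,9-trimethyl-5-methylidenespiro[5.5]undecane (CNP0211773.1; (2S,3S,6S,10R) in chamigrene numbering)
Conditions: 1-chloro-N,N,2-trimethylprop-1-en-1-amine (1.5 equiv), CH2Cl2, 0 °C to rt
Reagents that add atoms: 1-chloro-N,N,2-trimethylprop-1-en-1-amine CC(C)=C(Cl)N(C)C
Why: Neutral deoxychlorination with an α-chloroenamine ionises the tertiary C3–O bond (SN1 with neighbouring-group participation) to a β-bromo cation that closes to the bromonium ion on the face of the C2 bromine, and chloride opens it anti at the tertiary carbon, giving the trans C2–Br/C3–Cl pair from either C3 epimer without free HCl that would attack the exocyclic alkene.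

## Compound list

1 | (R)-(+)-citronellal, (3R)-3,7-dimethyloct-6-enal | O=CC[C@H](C)CCC=C(C)C | starting material
2 | (3R)-3,7-dimethylocta-1,6-dien-1-yl acetate (E/Z mixture, E isomer written) | CC(=O)O/C=C/[C@H](C)CCC=C(C)C | intermediate
3 | (1S,3R,6R)-3-bromo-2,2,6-trimethylcyclohexane-1-carbaldehyde | Br[C@H]1C(C)(C)[C@@H](C=O)[C@H](C)CC1 | intermediate
4 | (5R)-5-bromo-2,6,6-trimethylcyclohex-1-ene-1-carbaldehyde | O=CC1=C(C)CC[C@@H](Br)C1(C)C | intermediate
5 | methyl vinyl ketone (but-3-en-2-one) | C=CC(C)=O | starting material
6 | (E)-[(3R)-3-bromo-2,2-dimethyl-6-methylidenecyclohexylidene]methanol (photodienol, not isolated) | O/C=C1\C(=C)CC[C@@H](Br)C1(C)C | intermediate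
7 | (1S,3R)-3-bromo-2,2-dimethyl-6-methylidene-1-(3-oxobutyl)cyclohexane-1-carbaldehyde (keto aldehyde, not isolated) | Br[C@H]1C(C)(C)[C@](C=O)(CCC(C)=O)C(=C)CC1 | intermediate
8 | (6S,8R)-8-bromo-7,7-dimethyl-11-methylidenespiro[5.5]undec-1-en-3-one | Br[C@H]1C(C)(C)[C@]2(CCC(=O)C=C2)C(=C)CC1 | intermediate
9 | triethyl{[(6S,8R)-8-bromo-7,7-dimethyl-11-methylidenespiro[5.5]undec-2-en-3-yl]oxy}silane (silyl enol ether, not isolated) | Br[C@H]1C(C)(C)[C@]2(CCC(O[Si](CC)(CC)CC)=CC2)C(=C)CC1 | intermediate
10 | (2S,6S,8R)-2,8-dibromo-7,7-dimethyl-11-methylidenespiro[5.5]undecan-3-one | Br[C@H]1C(C)(C)[C@]2(CCC(=O)[C@@H](Br)C2)C(=C)CC1 | intermediate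
11 | (2S,3R,6S,8R)-2,8-dibromo-3,7,7-trimethyl-11-methylidenespiro[5.5]undecan-3-ol (C3 epimer from equatorial attack written) | Br[C@H]1C(C)(C)[C@]2(CC[C@](O)(C)[C@@H](Br)C2)C(=C)CC1 | intermediate
12 | (2R,6S,8S,9S)-2,8-dibromo-9-chloro-1,1,9-trimethyl-5-methylidenespiro[5.5]undecane | C=C1CC[C@@H](Br)C(C)(C)[C@]12CC[C@](C)(Cl)[C@@H](Br)C2 | target

## Step count and risks

Total step count: 7. Longest linear sequence: 7 steps, from 1.

The three steps most likely to fail:

Step 2. The bromonium ion may attack the enol acetate instead of the trisubstituted alkene, or the enol acetate may be too weak a terminator. The fallback sets out from 2 and closes ring A with Hg(OTf)2–PhNMe2 (MeNO2, −20 °C, then aqueous NaCl), a divalent mercury cation–olefin cyclization through the same chair, to give chloro[(1R,3S,4R)-3-formyl-2,2,4-trimethylcyclohexyl]mercury F1. Bromodemercuration with retention (Br2, LiBr, pyridine, dark, 0 °C) then returns to the route at 3.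

Step 4 (the proposed new step). The dienolate may add to 5 through its γ-carbon C14 instead of C6, the dienol may reketonize faster than it is trapped, or 5 may polymerise under irradiation. The fallback uses known chemistry and sets out from 4: irradiate 4 alone with catalytic 1,2-dimethylimidazole in MeOH (established photodeconjugation) and isolate (1S,3R)-3-bromo-2,2-dimethyl-6-methylidenecyclohexane-1-carbaldehyde F2. F2 is then spiroannulated thermally with 5 (pyrrolidine enamine Michael addition, hydrolysis, then KOH/MeOH aldol condensation), which returns to the route at 8.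

Step 7. Ionisation at C3 may end in elimination (vinyl or allylic bromide) or chloride may open the bromonium ion at C2. The fallback sets out from 8: MeLi/CeCl3 1,2-addition gives (6S,8R)-8-bromo-3,7,7-trimethyl-11-methylidenespiro[5.5]undec-1-en-3-ol F3. Ionic reductive transposition (Et3SiH, BF3·OEt2, −78 °C) gives (6S,8R)-8-bromo-3,7,7-trimethyl-11-methylidenespiro[5.5]undec-2-ene F4 (10-bromo-β-chamigrene). Anti bromochlorination of the ring B alkene with Bu4N[BrCl2] (CH2Cl2, −78 °C) comes back to the route at 12. Here the face selectivity rests on substrate control alone, and conformational analysis suggests the C2/C3 diastereomer of 12 may predominate, so the two would have to be separated.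

## Further compounds

F1 | step 2 | chloro[(1R,3S,4R)-3-formyl-2,2,4-trimethylcyclohexyl]mercury | Cl[Hg][C@H]1C(C)(C)[C@@H](C=O)[C@H](C)CC1
F2 | step 4 | (1S,3R)-3-bromo-2,2-dimethyl-6-methylidenecyclohexane-1-carbaldehyde | Br[C@H]1C(C)(C)[C@@H](C=O)C(=C)CC1
F3 | step 7 | (6S,8R)-8-bromo-3,7,7-trimethyl-11-methylidenespiro[5.5]undec-1-en-3-ol (C3 epimer mixture) | Br[C@H]1C(C)(C)[C@]2(CCC(C)(O)C=C2)C(=C)CC1
F4 | step 7 | (6S,8R)-8-bromo-3,7,7-trimethyl-11-methylidenespiro[5.5]undec-2-ene | Br[C@H]1C(C)(C)[C@]2(CCC(C)=CC2)C(=C)CC1
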